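**Plan**
1. Retrosynthetic cuts, in order: the two acyl–O bonds (at C2 and C6); the C4–isopropyl bond, back to a C4 ketone; the C5–H/C6–O pair, back to a C5=C6 alkene; C1–C10 by a retro-[3,3] shift; and last C5–C6, between a cyclopentenone and a cyclopropane.
2. Enabling feature: in ring B, the C8=C9 alkene and the oxygenated C5–C6 edge flank the single methylene C7, and C1–C10 is the bond opposite C7. With C5=C6 unsaturated, ring B is a cyclohepta-1,4-diene. That is the retron of a cis-divinylcyclopropane in which C6–C7–C8 is a temporary three-membered ring, and C1=C5 of ring A and C9=C10 are the two vinyl arms.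
3. Forward order: ring A (bromo enone 5) is made from a silyloxycyclopentenone and the vinylcyclopropane 11 from propargyl alcohol, and a Negishi coupling joins them at C5–C6. The Cope rearrangement then closes ring B and delivers the quaternary C1, the C8=C9 alkene and an enone handle for C4–C6. Isopropyl addition, epoxidation, reductive opening, redox inversion at C6 and two esterifications follow.
4. Stereochemistry: C2 comes from the chiral pool, and C6/C8 of the cyclopropane from a ligand-controlled Simmons–Smith reaction. C1 is set by chirality transfer through the boat transition state, matched with attack anti to the C2 silyloxy group. C4 is set by α-face Grignard addition, C5 by hydrogen-atom transfer anti to the β substituents, and C6 by a SmI2 reduction that gives the equatorial alcohol.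

Key step: step 9

Numbering (daucane): C1 quaternary carbon with methyl, C2 CH–O(angeloyl), C3 CH2, C4 C(OH)(i-Pr), C5 ring-fusion CH, C6 CH–O(anisoyl), C7 CH2, C8 =C(CH3), C9 =CH, C10 CH2. Ring A is C1–C5 and ring B is C1, C5–C10. β is the face of the angular methyl group.
Assumption: the (4R,5R)-dioxaborolane ligand is taken to show, with alkenol 8, the same facial sense that it shows with other substituted allylic alcohols; if not, its antipode would be used.

Step 1
Reactants: 1 (4R)-4-(tert-butyldimethylsilyloxy)cyclopent-2-en-1-one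
Product: 2 [(3R,4R)-4-(tert-butyldimethylsilyloxy)-3-methylcyclopent-1-en-1-yl]oxy(trimethyl)silane
Conditions: MeLi, CuI, Et2O, 0 °C; then 1, TMSCl, THF, −78 °C
Reagents that add atoms: methyllithium [Li]C; chlorotrimethylsilane C[Si](C)(C)Cl
Why: Cuprate conjugate addition with in situ silylation should add methyl anti to the silyloxy group, the chlorosilane trapping the enolate before it can expel silanolate; the new C1 centre is erased in step 2.

Step 2
Reactants: 2 [(3R,4R)-4-(tert-butyldimethylsilyloxy)-3-methylcyclopent-1-en-1-yl]oxy(trimethyl)silane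
Product: 3 (4R)-4-(tert-butyldimethylsilyloxy)-3-methylcyclopent-2-en-1-one
Conditions: Pd(OAc)2 (10 mol %), O2 (1 atm), DMSO, 25–40 °C
Reagents that add atoms: none
Why: In this aerobic Saegusa–Ito oxidation the palladium enolate carries a β-hydrogen only on C1, so the alkene can form only between C5 and C1, and the C2 centre is not touched.

Step 3
Reactants: 3 (4R)-4-(tert-butyldimethylsilyloxy)-3-methylcyclopent-2-en-1-one
Product: 5 (4R)-2-bromo-4-(tert-butyldimethylsilyloxy)-3-methylcyclopent-2-en-1-one, via dibromo ketone 4 (not isolated)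
Conditions: Br2, CH2Cl2, −78 °C; then Et3N, −78 to 0 °C
Reagents that add atoms: bromine BrBr
Why: Bromine addition followed by dehydrobromination is the standard route to 2-bromo-3-methylcyclopentenones; the amine removes the acidic α-hydrogen and the tertiary β-bromide leaves.

Step 4
Reactants: 6 prop-2-yn-1-ol
Product: 8 (2Z)-3-iodo-2-methylprop-2-en-1-ol, via alkenylmagnesium alkoxide 7 (not isolated)
Conditions: MeMgBr (2.5 equiv), CuI (10 mol %), Et2O, −10 °C to rt; then I2, −10 °C; then H2O
Reagents that add atoms: methylmagnesium bromide C[Mg]Br; iodine [I][I]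
Why: Alkoxide-directed, copper-catalysed anti-carbomagnesiation places methyl on the internal carbon and magnesium cis to the CH2O group, and iodinolysis proceeds with retention to give the Z iodide.

Step 5
Reactants: 8 (2Z)-3-iodo-2-methylprop-2-en-1-ol
Product: 9 [(1R,2R)-2-iodo-1-methylcyclopropyl]methanol
Conditions: Et2Zn, CH2I2, DME, CH2Cl2, −10 °C; (4R,5R)-2-butyl-N,N,N',N'-tetramethyl-1,3,2-dioxaborolane-4,5-dicarboxamide (1.2 equiv), −10 °C to rt; then H2O
Reagents that add atoms: diiodomethane C(I)I
Why: In the asymmetric Simmons–Smith reaction (Charette modification), also used on halogenated allylic alcohols, the ligand-bound zinc alkoxide fixes the alkene face and the syn addition keeps iodine cis to CH2OH, which sets C6 and C8.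

Step 6
Reactants: 9 [(1R,2R)-2-iodo-1-methylcyclopropyl]methanol
Product: 10 (1R,2R)-2-iodo-1-methylcyclopropane-1-carbaldehyde
Conditions: Dess–Martin periodinane, CH2Cl2, 0 °C to rt
Reagents that add atoms: none
Why: Dess–Martin oxidation stops at the aldehyde, and the carbon next to the carbonyl (C8) is quaternary, so it cannot epimerise.

Step 7
Reactants: 10 (1R,2R)-2-iodo-1-methylcyclopropane-1-carbaldehyde
Product: 11 (1R,2R)-1-ethenyl-2-iodo-1-methylcyclopropane
Conditions: Ph3PCH3Br, KHMDS, THF, 0 °C; then 10, −78 to 0 °C (product kept as a solution)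
Reagents that add atoms: methyltriphenylphosphonium bromide C[P+](c1ccccc1)(c1ccccc1)c1ccccc1.[Br-]
Why: Wittig methylenation of a non-enolisable aldehyde installs C10, and the cyclopropyl iodide is inert to the ylide.

Step 8
Reactants: 11 (1R,2R)-1-ethenyl-2-iodo-1-methylcyclopropane; 5 (4R)-2-bromo-4-(tert-butyldimethylsilyloxy)-3-methylcyclopent-2-en-1-one
Product: 14 (4R)-4-(tert-butyldimethylsilyloxy)-2-[(1R,2R)-2-ethenyl-2-methylcyclopropyl]-3-methylcyclopent-2-en-1-one, via cyclopropyllithium 12 (not isolated), via cyclopropylzinc bromide 13 (not isolated)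
Conditions: t-BuLi (2.0 equiv), Et2O, −78 °C; ZnBr2, THF, −78 to 0 °C; then 5, Pd2(dba)3 (2.5 mol %), SPhos (10 mol %), THF, rt
Reagents that add atoms: none
Why: Iodine–lithium exchange, transmetalation to zinc and Negishi coupling all proceed with retention at the configurationally stable cyclopropyl carbon, so the C5–C6 bond forms with the two alkenyl groups cis on the three-membered ring, and the organozinc tolerates the enone.

Step 9
Reactants: 14 (4R)-4-(tert-butyldimethylsilyloxy)-2-[(1R,2R)-2-ethenyl-2-methylcyclopropyl]-3-methylcyclopent-2-en-1-one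
Product: 15 (3R,3aR)-3-(tert-butyldimethylsilyloxy)-3a,6-dimethyl-3,3a,4,7-tetrahydroazulen-1(2H)-one
Conditions: toluene (0.02 M), BHT (cat.), 110 °C, sealed tube
Reagents that add atoms: none
Why: On heating, 14 should undergo the concerted [3,3]-sigmatropic divinylcyclopropane–cycloheptadiene (Cope) rearrangement through the endo boat transition state, in which the strained C6–C8 bond breaks while C10 bonds to C1 and the π bonds move to C5=C6 and C8=C9. The closest known reaction type is the thermolysis of 2-vinylcyclopropyl-substituted 2-methylcyclopentenones to hydroazulenones with an angular methyl group. Ring B closes by a three-to-seven ring expansion (C1–C10 made, C6–C8 lost), and the boat geometry allows only cis alkenes in the new ring, with C7 cis to C1 across C5=C6. The one new stereocentre, quaternary C1, is controlled by chirality transfer from the cyclopropane: with the (R,R) ring the boat can form only when C7–C8 lie under the α face of ring A, so C10 bonds to that face and the methyl group ends β, and this is also the face anti to the C2 silyloxy group (matched case). The rearrangement must outrun homolytic cis–trans stereomutation of the cyclopropane and thermal loss of silanol, which the cis geometry fixed in steps 4 and 5, the release of ring strain and a neutral, base-free, dilute medium should secure. The methyl group on C1 points at C7 in the transition state and raises the barrier, hence heating to about 110 °C rather than reaction at room temperature.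

Step 10
Reactants: 15 (3R,3aR)-3-(tert-butyldimethylsilyloxy)-3a,6-dimethyl-3,3a,4,7-tetrahydroazulen-1(2H)-one
Product: 16 2β-(tert-butyldimethylsilyloxy)dauca-5,8-dien-4β-ol
Conditions: i-PrMgCl, LaCl3·2LiCl, THF, −20 to 0 °C; then H2O
Reagents that add atoms: isopropylmagnesium chloride CC(C)[Mg]Cl
Why: In this lanthanide-assisted Grignard 1,2-addition the additive suppresses enolisation, β-hydride reduction and loss of the β-silyloxy group, and the nucleophile should attack C4 from the α face because the β face carries the cis-1,3 silyloxy group and the angular methyl, which sets the 4β-hydroxyl.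

Step 11
Reactants: 16 2β-(tert-butyldimethylsilyloxy)dauca-5,8-dien-4β-ol
Product: 17 2β-(tert-butyldimethylsilyloxy)-5β,6β-epoxydauc-8-en-4β-ol
Conditions: VO(acac)2 (5 mol %), t-BuOOH, CH2Cl2, 0 °C to rt
Reagents that add atoms: tert-butyl hydroperoxide CC(C)(C)OO
Why: In the hydroxyl-directed vanadium-catalysed epoxidation the tertiary allylic alcohol binds the metal peroxide, so only C5=C6 reacts, C8=C9 is spared, and oxygen arrives syn to the 4β-hydroxyl on the convex β face.

Step 12
Reactants: 17 2β-(tert-butyldimethylsilyloxy)-5β,6β-epoxydauc-8-en-4β-ol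
Product: 18 2β-(tert-butyldimethylsilyloxy)-5αH-dauc-8-ene-4β,6β-diol
Conditions: Cp2TiCl2 (10 mol %), Mn, 2,4,6-collidine hydrochloride, 1,4-cyclohexadiene, THF, rt
Reagents that add atoms: none
Why: In the titanocene-catalysed reductive epoxide opening (Nugent–RajanBabu type, known to turn trisubstituted 2,3-epoxy alcohols into 1,3-diols) trivalent titanium cleaves C5–O to the tertiary C5 radical, and cyclohexadiene should deliver hydrogen to the α face, anti to the angular methyl and the two β oxygen substituents, which sets 5α-H and the trans ring fusion.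

Step 13
Reactants: 18 2β-(tert-butyldimethylsilyloxy)-5αH-dauc-8-ene-4β,6β-diol
Product: 19 2β-(tert-butyldimethylsilyloxy)-4β-hydroxy-5αH-dauc-8-en-6-one
Conditions: Dess–Martin periodinane, CH2Cl2, 0 °C to rt
Reagents that add atoms: none
Why: Dess–Martin oxidation takes only the secondary alcohol under near-neutral conditions that spare the β-hydroxy ketone and leave C8=C9 out of conjugation, and the trans-fused C5 epimer should also be the more stable one because it keeps C6 trans to the isopropyl group.

Step 14
Reactants: 19 2β-(tert-butyldimethylsilyloxy)-4β-hydroxy-5αH-dauc-8-en-6-one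
Product: 20 2β-(tert-butyldimethylsilyloxy)-5αH-dauc-8-ene-4β,6α-diol
Conditions: SmI2 (2.5 equiv), H2O, THF, 0 °C
Reagents that add atoms: none
Why: In the single-electron reduction of a β-hydroxy ketone with SmI2, the ketyl held by the C4 oxygen is reduced and protonated to the more stable equatorial 6α-alcohol, free of the 1,3-diaxial contact with the angular methyl, whereas hydride reagents would attack from the open α side and give back the axial alcohol 18.

Step 15
Reactants: 20 2β-(tert-butyldimethylsilyloxy)-5αH-dauc-8-ene-4β,6α-diol; 21 4-methoxybenzoyl chloride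
Product: 22 2β-(tert-butyldimethylsilyloxy)-6α-(4-methoxybenzoyloxy)-5αH-dauc-8-en-4β-ol
Conditions: Et3N, DMAP (cat.), CH2Cl2, 0 °C to rt
Reagents that add atoms: none
Why: DMAP-catalysed acylation reaches only the secondary equatorial C6 hydroxyl, and the tertiary C4 hydroxyl stays free.

Step 16
Reactants: 22 2β-(tert-butyldimethylsilyloxy)-6α-(4-methoxybenzoyloxy)-5αH-dauc-8-en-4β-ol
Product: 23 6α-(4-methoxybenzoyloxy)-5αH-dauc-8-ene-2β,4β-diol
Conditions: HF·pyridine, THF, 0 °C to rt
Reagents that add atoms: none
Why: Fluoride-induced desilylation in a weakly acidic medium frees the C2 hydroxyl without ester cleavage or acyl migration.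

Step 17
Reactants: 23 6α-(4-methoxybenzoyloxy)-5αH-dauc-8-ene-2β,4β-diol; 24 angelic acid, (2Z)-2-methylbut-2-enoic acid
Product: 26 (1R,3R,3aS,4S,8aR)-3-hydroxy-4-(4-methoxybenzoyloxy)-6,8a-dimethyl-3-(propan-2-yl)-1,2,3,3a,4,5,8,8a-octahydroazulen-1-yl (2Z)-2-methylbut-2-enoate, via mixed anhydride 25 (not isolated)
Conditions: 24, 2,4,6-trichlorobenzoyl chloride, Et3N, toluene, rt; then 23, 80 °C
Reagents that add atoms: none
Why: Yamaguchi mixed-anhydride esterification run without a nucleophilic catalyst is the established way to transfer the angeloyl group to hindered secondary alcohols without Z-to-E isomerisation, and the tertiary alcohol does not react.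

**Compound list**
1 | (4R)-4-(tert-butyldimethylsilyloxy)cyclopent-2-en-1-one | O=C1C[C@@H](O[Si](C)(C)C(C)(C)C)C=C1 | starting material
2 | [(3R,4R)-4-(tert-butyldimethylsilyloxy)-3-methylcyclopent-1-en-1-yl]oxy(trimethyl)silane (methyl trans to OTBS) | C[C@@H]1C=C(O[Si](C)(C)C)C[C@H]1O[Si](C)(C)C(C)(C)C | intermediate
3 | (4R)-4-(tert-butyldimethylsilyloxy)-3-methylcyclopent-2-en-1-one | O=C1C[C@@H](O[Si](C)(C)C(C)(C)C)C(C)=C1 | intermediate
4 | (4R)-2,3-dibromo-4-(tert-butyldimethylsilyloxy)-3-methylcyclopentan-1-one (mixture at C2 and C3) | O=C1C[C@@H](O[Si](C)(C)C(C)(C)C)C(C)(Br)C1Br | intermediate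
5 | (4R)-2-bromo-4-(tert-butyldimethylsilyloxy)-3-methylcyclopent-2-en-1-one | O=C1C[C@@H](O[Si](C)(C)C(C)(C)C)C(C)=C1Br | intermediate
6 | prop-2-yn-1-ol | C#CCO | starting material
7 | (Z)-3-(bromomagnesiooxy)-2-methylprop-1-enylmagnesium bromide | Br[Mg]/C=C(/C)CO[Mg]Br | intermediate
8 | (2Z)-3-iodo-2-methylprop-2-en-1-ol | I/C=C(/C)CO | intermediate
9 | [(1R,2R)-2-iodo-1-methylcyclopropyl]methanol (I cis to CH2OH) | I[C@@H]1C[C@]1(C)CO | intermediate
10 | (1R,2R)-2-iodo-1-methylcyclopropane-1-carbaldehyde | I[C@@H]1C[C@]1(C)C=O | intermediate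
11 | (1R,2R)-1-ethenyl-2-iodo-1-methylcyclopropane (I cis to vinyl) | I[C@@H]1C[C@]1(C)C=C | intermediate
12 | cis-(2-ethenyl-2-methylcyclopropyl)lithium, configuration of 11 retained | [Li][C@@H]1C[C@]1(C)C=C | intermediate
13 | cis-(2-ethenyl-2-methylcyclopropyl)zinc bromide, configuration of 11 retained | Br[Zn][C@@H]1C[C@]1(C)C=C | intermediate
14 | (4R)-4-(tert-butyldimethylsilyloxy)-2-[(1R,2R)-2-ethenyl-2-methylcyclopropyl]-3-methylcyclopent-2-en-1-one | O=C1C[C@@H](O[Si](C)(C)C(C)(C)C)C(C)=C1[C@@H]2C[C@]2(C)C=C | intermediate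
15 | (3R,3aR)-3-(tert-butyldimethylsilyloxy)-3a,6-dimethyl-3,3a,4,7-tetrahydroazulen-1(2H)-one | O=C1C[C@@H](O[Si](C)(C)C(C)(C)C)[C@]2(C)CC=C(C)CC=C12 | intermediate
16 | 2β-(tert-butyldimethylsilyloxy)dauca-5,8-dien-4β-ol | CC(C)[C@]1(O)C[C@@H](O[Si](C)(C)C(C)(C)C)[C@]2(C)CC=C(C)CC=C12 | intermediate
17 | 2β-(tert-butyldimethylsilyloxy)-5β,6β-epoxydauc-8-en-4β-ol | CC(C)[C@]1(O)C[C@@H](O[Si](C)(C)C(C)(C)C)[C@]2(C)CC=C(C)C[C@H]3O[C@@]123 | intermediate
18 | 2β-(tert-butyldimethylsilyloxy)-5αH-dauc-8-ene-4β,6β-diol | CC(C)[C@]1(O)C[C@@H](O[Si](C)(C)C(C)(C)C)[C@]2(C)CC=C(C)C[C@@H](O)[C@@H]12 | intermediate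
19 | 2β-(tert-butyldimethylsilyloxy)-4β-hydroxy-5αH-dauc-8-en-6-one | CC(C)[C@]1(O)C[C@@H](O[Si](C)(C)C(C)(C)C)[C@]2(C)CC=C(C)CC(=O)[C@@H]12 | intermediate
20 | 2β-(tert-butyldimethylsilyloxy)-5αH-dauc-8-ene-4β,6α-diol | CC(C)[C@]1(O)C[C@@H](O[Si](C)(C)C(C)(C)C)[C@]2(C)CC=C(C)C[C@H](O)[C@@H]12 | intermediate
21 | 4-methoxybenzoyl chloride | COc1ccc(cc1)C(=O)Cl | starting material
22 | 2β-(tert-butyldimethylsilyloxy)-6α-(4-methoxybenzoyloxy)-5αH-dauc-8-en-4β-ol | CC(C)[C@]1(O)C[C@@H](O[Si](C)(C)C(C)(C)C)[C@]2(C)CC=C(C)C[C@H](OC(=O)c3ccc(OC)cc3)[C@@H]12 | intermediate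
23 | 6α-(4-methoxybenzoyloxy)-5αH-dauc-8-ene-2β,4β-diol | CC(C)[C@]1(O)C[C@@H](O)[C@]2(C)CC=C(C)C[C@H](OC(=O)c3ccc(OC)cc3)[C@@H]12 | intermediate
24 | angelic acid, (2Z)-2-methylbut-2-enoic acid | C/C=C(/C)C(=O)O | starting material
25 | (2Z)-2-methylbut-2-enoic 2,4,6-trichlorobenzoic anhydride | C/C=C(/C)C(=O)OC(=O)c1c(Cl)cc(Cl)cc1Cl | intermediate
26 | 2β-angeloyloxy-6α-(4-methoxybenzoyloxy)-5αH-dauc-8-en-4β-ol (CNP0204191.1) | C/C=C(/C)C(=O)O[C@@H]1C[C@@](O)(C(C)C)[C@@H]2[C@@H](OC(=O)c3ccc(OC)cc3)CC(C)=CC[C@]21C | target

**Totals and risks**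

Total step count: 17. Longest linear sequence: 14 steps (steps 4 to 17, from prop-2-yn-1-ol).

Steps most likely to fail:

Step 9. At the temperature that the methyl group on C1 demands, homolytic stereomutation of the cyclopropane or elimination of silanol from ring A may compete with the rearrangement and erode the chirality transfer. The fallback closes ring B at C8=C9 instead and sets out from 3. Copper-mediated conjugate allylation (allylMgBr, CuBr·SMe2, TMSCl, THF, −78 °C) anti to the silyloxy group would give the allylated silyl enol ether F1, which already holds quaternary C1. A Mukaiyama aldol addition to 3-methylbut-3-enal (BF3·OEt2, CH2Cl2, −78 °C) would give the aldol adduct F2. Mesylation and elimination (MsCl, Et3N) would give the E-configured trienone F3. Ring-closing metathesis with second-generation Grubbs catalyst (CH2Cl2, reflux) would come back to the route at 15.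

Step 12. Hydrogen-atom transfer to the planar C5 radical may show poor facial selectivity, or the radical may be trapped by a second trivalent titanium and lose the C4 oxygen. The fallback replaces the radical by a stereospecific 1,2-hydride shift and sets out from 15. Luche reduction (NaBH4, CeCl3, MeOH) from the α face would give the 4β-allylic alcohol F4. Directed epoxidation (VO(acac)2, t-BuOOH) would give the syn epoxy alcohol F5. Treatment with BF3·OEt2 (CH2Cl2, −78 °C) would trigger a semipinacol rearrangement in which the α-oriented C4 hydrogen migrates to C5 anti to the breaking C5–O bond, giving the trans-fused hydroxy ketone F6. Addition of i-PrMgCl/LaCl3·2LiCl from the α face would come back to the route at 18.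

Step 14. Protonation of the organosamarium intermediate may occur with poor facial selectivity, so that the axial 6β-alcohol forms again. The fallback inverts C6 by substitution instead of by redox chemistry. Setting out from 18, Mitsunobu esterification with 4-methoxybenzoic acid (PPh3, DIAD, toluene) would displace the activated axial 6β-oxygen from the opposite side. It would come back to the route at 22, skipping 19 and 20.

**Further compounds**
F1 | step 9 | trimethylsilyl enol ether of 3-allyl-4-(tert-butyldimethylsilyloxy)-3-methylcyclopentanone, allyl trans to OTBS | C=CC[C@]1(C)C=C(O[Si](C)(C)C)C[C@H]1O[Si](C)(C)C(C)(C)C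
F2 | step 9 | 3-allyl-4-(tert-butyldimethylsilyloxy)-2-(1-hydroxy-3-methylbut-3-enyl)-3-methylcyclopentanone (mixture at C5 and C6) | C=CC[C@]1(C)C(C(O)CC(C)=C)C(=O)C[C@H]1O[Si](C)(C)C(C)(C)C
F3 | step 9 | (2E)-3-allyl-4-(tert-butyldimethylsilyloxy)-3-methyl-2-(3-methylbut-3-enylidene)cyclopentanone | C=CC[C@]1(C)/C(=C\CC(C)=C)C(=O)C[C@H]1O[Si](C)(C)C(C)(C)C
F4 | step 12 | 4β-alcohol from 15: 3-(tert-butyldimethylsilyloxy)-3a,6-dimethyl-1,2,3,3a,4,7-hexahydroazulen-1-ol, OH cis to OTBS | O[C@H]1C[C@@H](O[Si](C)(C)C(C)(C)C)[C@]2(C)CC=C(C)CC=C12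
F5 | step 12 | 5β,6β-epoxide of F4, oxygen syn to the hydroxyl | O[C@H]1C[C@@H](O[Si](C)(C)C(C)(C)C)[C@]2(C)CC=C(C)C[C@H]3O[C@@]123
F6 | step 12 | trans-fused 6β-hydroxy-4-ketone with 5α-H (isopropyl still absent) | O=C1C[C@@H](O[Si](C)(C)C(C)(C)C)[C@]2(C)CC=C(C)C[C@@H](O)[C@@H]12
F0 | step 14 | none | none
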